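**Plan**
- Cuts: the inner aryl ring (aryl C-1 biaryl carbon, C-2 oxygen-bearing, C-5 allyl-bearing) is opened across C3–C4 and C5–C6 into a 2-(decalinyloxy)-3-aryl-1,3-butadiene and methyl propiolate. The O–C(=CH2) carbon of the diene goes back to the carbonyl of an ester of the decalin C-2 alcohol, and the C-5 allyl group is cut at ArCH2–CH=CH2.
- Enabling feature: the ether oxygen sits on aryl C-2, next to the biaryl carbon C-1 and para to the allyl carbon C-5. While this ring is not yet aromatic, C-2–O is only an enol ether of the tertiary decalin alcohol, so the crowded aryl–O–C(tert) bond never has to be made by substitution.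
- Forward order: cyclohexane ring of dihydrocarvone, second decalin ring by Robinson annulation, O-acylation with the outer-ring arylacetic acid, two methylenations to the diene, [4+2] and dehydrogenation to close the inner aryl ring, then ester-to-allyl conversion and desilylation.
- Stereochemistry: C-7 comes from (R)-carvone-derived dihydrocarvone and C-4a from the (R)-1-phenylethylamine imine Michael addition. C-8a is set by Li/NH3 (trans fusion) and C-2 by equatorial methyl delivery to the ketone; the C-2–O bond is not broken afterwards.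

Key step: step 14

Assumption: commercial (+)-dihydrocarvone (the 1,4-reduction product of (R)-carvone, sold as a mixture of C-2 epimers, mainly 2R,5R) is used as such; C-2 is planar in the enamine of step 1, so both epimers converge.

Abbreviations: decalin atoms carry naphthalene numbering (C-2 carbinol carbon, C-4a methyl-bearing ring fusion, C-7 side-chain carbon, C-8a ring-fusion CH). Dec = (2R,4aS,7R,8aS)-2,4a-dimethyl-7-[2-(triethylsilyloxy)propan-2-yl]decahydronaphthalen-2-yl. Ar = 3-allyl-4-(tert-butyldimethylsilyloxy)phenyl.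

**Route**

Step 1
Reactants: 1 (+)-dihydrocarvone; 2 methyl vinyl ketone
Product: 5 (2S,5R)-2-methyl-2-(3-oxobutyl)-5-(prop-1-en-2-yl)cyclohexan-1-one, via phenylethyl ketimine 3 (not isolated), via Michael-adduct ketimine 4 (not isolated)
Conditions: (R)-(+)-1-phenylethylamine, TsOH (cat.), toluene, reflux, Dean–Stark; then 2, THF, 40 °C; then 20% aq. AcOH, rt
Reagents that add atoms: water, O (returns the ketone oxygen on hydrolysis)
Why: d'Angelo asymmetric Michael addition: the more substituted secondary enamine tautomer of ketimine 3 adds to the enone through a compact aza-ene-like transition state on the face away from the phenyl group of the auxiliary, which should set the quaternary centre as S with the methyl cis to the isopropenyl group, and mild acid then hydrolyses imine 4.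

Step 2
Reactants: 5 diketone
Product: 7 (4aS,7R)-4a-methyl-7-(prop-1-en-2-yl)-4,4a,5,6,7,8-hexahydronaphthalen-2(3H)-one, via bicyclic ketol 6 (not isolated)
Conditions: NaOMe (0.3 equiv), MeOH, rt → 60 °C
Reagents that add atoms: none
Why: Intramolecular aldol condensation (second half of a Robinson annulation): the methyl-ketone enolate closes the new six-membered ring on the ring carbonyl, ketol 6 loses water by E1cB, and neither the quaternary C-4a nor the remote C-7 can epimerise.

Step 3
Reactants: 7 enone
Product: 8 (4aS,7R,8aS)-4a-methyl-7-(prop-1-en-2-yl)octahydronaphthalen-2(1H)-one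
Conditions: Li, NH3(l)/THF, t-BuOH (1 equiv), −78 °C; then solid NH4Cl
Reagents that add atoms: none
Why: Dissolving-metal (Birch-type) enone reduction: the β-carbon C-8a is protonated axially, anti to the angular methyl, so the trans-fused decalone (8aS) should predominate as in 3-keto-Δ4-steroid reductions, while the isolated isopropenyl alkene is not reduced.

Step 4
Reactants: 8 trans-decalone
Product: 9 (4aS,7R,8aS)-7-(2-hydroxypropan-2-yl)-4a-methyloctahydronaphthalen-2(1H)-one
Conditions: Co(acac)2 (20 mol%), PhSiH3, O2 (1 atm), i-PrOH, rt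
Reagents that add atoms: dioxygen, O=O
Why: Mukaiyama hydration (cobalt-hydride hydrogen-atom transfer): H-atom transfer to the 1,1-disubstituted alkene gives the tertiary radical, which is trapped by O2 and reduced by the silane to the Markovnikov tertiary alcohol, leaving the ketone and the three stereocentres untouched.

Step 5
Reactants: 9 hydroxy ketone
Product: 10 (4aS,7R,8aS)-4a-methyl-7-[2-(triethylsilyloxy)propan-2-yl]octahydronaphthalen-2(1H)-one
Conditions: TESOTf, 2,6-lutidine, CH2Cl2, −78 → 0 °C
Reagents that add atoms: triethylsilyl triflate, CC[Si](CC)(CC)OS(=O)(=O)C(F)(F)F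
Why: Silyl triflate with a hindered pyridine is the standard silylation of a tertiary alcohol, and at low temperature 2,6-lutidine should not convert the ketone into a silyl enol ether.

Step 6
Reactants: 10 silyloxy ketone
Product: 11 (2R,4aS,7R,8aS)-2,4a-dimethyl-7-[2-(triethylsilyloxy)propan-2-yl]decahydronaphthalen-2-ol (Dec–OH)
Conditions: MeLi, ClTi(OiPr)3, Et2O, −40 °C; then 10, −40 °C → rt; then H2O
Reagents that add atoms: methyllithium, [Li]C (used as methyltitanium triisopropoxide formed in the flask, C[Ti](OC(C)C)(OC(C)C)OC(C)C)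
Why: Reetz-type organotitanium addition to a ketone: the bulky methyl–titanium reagent should enter along the equatorial trajectory, as bulky methyl–metal reagents do with 3-keto-5α-steroids, giving the axial C-2 hydroxyl trans to the angular methyl and an equatorial methyl, i.e. the 2R centre.

Step 7
Reactants: 12 4-hydroxyphenylacetic acid
Product: 13 prop-2-en-1-yl 2-[4-(prop-2-en-1-yloxy)phenyl]acetate
Conditions: allyl bromide (2.5 equiv), K2CO3, DMF, 60 °C
Reagents that add atoms: allyl bromide, C=CCBr
Why: Double SN2 O-alkylation (Williamson ether synthesis plus carboxylate alkylation) under carbonate base.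

Step 8
Reactants: 13 allyl ether ester
Product: 14 prop-2-en-1-yl 2-(3-allyl-4-hydroxyphenyl)acetate
Conditions: N,N-diethylaniline, 200 °C
Reagents that add atoms: none
Why: Aromatic Claisen rearrangement ([3,3]-sigmatropic shift, then tautomerisation) moves the O-allyl group to an ortho carbon; the two ortho positions are equivalent and the allyl ester is thermally inert.

Step 9
Reactants: 14 phenol
Product: 15 prop-2-en-1-yl 2-[3-allyl-4-(tert-butyldimethylsilyloxy)phenyl]acetate
Conditions: TBSCl, imidazole, DMF, rt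
Reagents that add atoms: tert-butyldimethylsilyl chloride, CC(C)(C)[Si](C)(C)Cl
Why: Imidazole-promoted silylation of a phenol (Corey protocol).

Step 10
Reactants: 15 allyl ester
Product: 16 2-[3-allyl-4-(tert-butyldimethylsilyloxy)phenyl]acetic acid (ArCH2CO2H)
Conditions: Pd(PPh3)4 (3 mol%), morpholine, THF, rt; then pH 4 buffer
Reagents that add atoms: none
Why: Tsuji–Trost deallylation: Pd(0) ionises only the allyl ester to a π-allyl complex that morpholine captures, so the C-allyl group and the base-sensitive aryl silyl ether should remain.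

Step 11
Reactants: 16 arylacetic acid; 11 Dec–OH
Product: 18 Dec 2-Ar-acetate (Dec–O–CO–CH2–Ar), via arylacetyl chloride 17 (not isolated)
Conditions: 16, (COCl)2, DMF (cat.), CH2Cl2, 0 °C → rt, evaporate; 11, n-BuLi, THF, −78 → 0 °C; then 17, −78 °C → rt
Reagents that add atoms: none
Why: Acylation of a lithium tert-alkoxide by an acid chloride is the classical route to esters of hindered tertiary alcohols (any arylketene formed by dehydrochlorination is trapped by the same alkoxide); only the acyl–O bond forms, so C-2 keeps its configuration.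

Step 12
Reactants: 18 arylacetate
Product: 21 Dec 2-Ar-prop-2-enoate (Dec–O–CO–C(=CH2)–Ar), via Mannich base 19 (not isolated), via trimethylammonium iodide 20 (not isolated)
Conditions: LiHMDS, THF, −78 °C; CH2=NMe2+ I−, −78 °C → rt; then MeI, CH2Cl2, rt; then 5% aq. NaHCO3, rt
Reagents that add atoms: Eschenmoser's salt, C=[N+](C)C.[I-]
Why: Mannich reaction of the ester lithium enolate with the iminium salt, then quaternisation and E1cB (Hofmann-type) elimination, is the standard α-methylenation of esters; the α-stereocentre of 19 and 20 disappears in the elimination.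

Step 13
Reactants: 21 acrylate
Product: 22 2-(Dec-oxy)-3-Ar-buta-1,3-diene
Conditions: Tebbe reagent (0.5 M in toluene), pyridine (cat.), THF, −40 °C → rt; 15% aq. NaOH quench; basic alumina
Reagents that add atoms: Tebbe reagent, C[Al-]1(C)C[Ti](C2C=CC=C2)(C2C=CC=C2)[Cl+]1
Why: Tebbe methylenation: the titanium methylidene adds [2+2] to the ester carbonyl and the oxatitanacyclobutane collapses to the enol ether and Ti=O, a reaction known to turn α,β-unsaturated esters into 2-alkoxy-1,3-dienes; terminal alkenes only exchange methylene degenerately and silyl ethers are inert.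

Step 14
Reactants: 22 diene; 23 methyl propiolate
Product: 24 methyl 4-(Dec-oxy)-5-Ar-cyclohexa-1,4-diene-1-carboxylate
Conditions: 23 (5 equiv), BHT (cat.), toluene, 90 °C, sealed base-washed tube
Reagents that add atoms: none
Why: A thermal, concerted but asynchronous normal-electron-demand [4π+2π] cycloaddition of the s-cis 2-alkoxydiene (HOMO) to the propiolate (LUMO) forms aryl C3–C4 and C5–C6 in one suprafacial step; the closest known reaction type is the Diels–Alder reaction of 2-alkoxy- and 2-silyloxy-1,3-dienes with propiolates, used to reach aryl ethers after dehydrogenation. The one new ring, the future inner aryl ring, is closed as a cyclohexa-1,4-diene by this intermolecular [4+2] annulation, both ring bonds arising in the same step. No stereocentre is created and the four decalin centres are remote spectators. The selectivity required is regiochemical: the oxygen lone pair on C-2 puts the largest HOMO coefficient on the adjacent diene terminus (future C-3), which bonds to the unsubstituted β-carbon of the propiolate, so the ester lands on C-5, para to oxygen. The 3-aryl group is the weaker donor and is twisted out of the diene plane by the neighbouring tert-alkoxy group, so it should not override this preference. Because C-2–O enters as an enol ether made from an ester, the tertiary carbon never undergoes substitution and keeps its configuration.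

Step 15
Reactants: 24 cyclohexadiene
Product: 25 methyl 4-(Dec-oxy)-3-Ar-benzoate
Conditions: DDQ (1.1 equiv), toluene, 0 °C → rt; basic alumina
Reagents that add atoms: none
Why: DDQ dehydrogenation of a 1,4-cyclohexadiene (hydride abstraction from a doubly allylic CH2, then proton loss) is fast at or below room temperature because it creates the arene; the enol ether becomes the aryl ether without touching C-2–O, and the allylarene and silyl ethers should react far more slowly.

Step 16
Reactants: 25 aryl ester
Product: 26 [4-(Dec-oxy)-3-Ar-phenyl]methanol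
Conditions: DIBAL-H (2.5 equiv), CH2Cl2, −78 → 0 °C; Rochelle salt
Reagents that add atoms: none
Why: DIBAL-H reduction of an aromatic ester to the benzylic alcohol; silyl ethers, alkenes and the aryl ether are inert.

Step 17
Reactants: 26 benzylic alcohol
Product: 27 4-(bromomethyl)-1-(Dec-oxy)-2-Ar-benzene
Conditions: CBr4, PPh3, 2,6-lutidine, CH2Cl2, −20 → 0 °C; used crude
Reagents that add atoms: carbon tetrabromide, BrC(Br)(Br)Br
Why: Appel bromination runs under neutral, buffered conditions and so avoids the acid that would cleave the tert-alkyl aryl ether.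

Step 18
Reactants: 27 benzylic bromide
Product: 28 4-allyl-1-(Dec-oxy)-2-Ar-benzene (bis-silyl ether of the target)
Conditions: CH2=CHMgBr (2 equiv), CuI (10 mol%), THF, −40 → 0 °C
Reagents that add atoms: vinylmagnesium bromide, C=C[Mg]Br
Why: Copper-catalysed sp3–sp2 cross-coupling of a benzylic bromide with a vinyl Grignard reagent is a standard way to make allylarenes.

Step 19
Reactants: 28 bis-silyl ether
Product: 29 target, (2R,4aS,7R,8aS)-2-[4-allyl-2-(3-allyl-4-hydroxyphenyl)phenoxy]-7-(2-hydroxypropan-2-yl)-2,4a-dimethyldecahydronaphthalene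
Conditions: TBAF (3 equiv), THF, rt → 40 °C; aq. NH4Cl
Reagents that add atoms: none
Why: Fluoride-mediated desilylation, driven by Si–F bond formation, should remove both the phenolic TBS and the tertiary TES group under non-acidic conditions that the tert-alkyl aryl ether and the allyl groups tolerate.

**Compound list**

1 | (+)-dihydrocarvone, (2R,5R)-2-methyl-5-(prop-1-en-2-yl)cyclohexan-1-one (commercial, with its C-2 epimer) | C[C@@H]1CC[C@@H](C(C)=C)CC1=O | starting material
2 | methyl vinyl ketone | C=CC(C)=O | starting material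
3 | N-[(1R)-1-phenylethyl] ketimine of 1 (C-2 epimers equilibrating) | CC1CC[C@@H](C(C)=C)CC1=N[C@H](C)c1ccccc1 | intermediate (not isolated)
4 | N-[(1R)-1-phenylethyl] ketimine of diketone 5 | CC(=O)CC[C@]1(C)CC[C@@H](C(C)=C)CC1=N[C@H](C)c1ccccc1 | intermediate (not isolated)
5 | (2S,5R)-2-methyl-2-(3-oxobutyl)-5-(prop-1-en-2-yl)cyclohexan-1-one | CC(=O)CC[C@]1(C)CC[C@@H](C(C)=C)CC1=O | intermediate
6 | (4aS,7R)-8a-hydroxy-4a-methyl-7-(prop-1-en-2-yl)octahydronaphthalen-2(1H)-one (carbinol configuration immaterial) | O=C1CC[C@]2(C)CC[C@@H](C(C)=C)CC2(O)C1 | intermediate (not isolated)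
7 | (4aS,7R)-4a-methyl-7-(prop-1-en-2-yl)-4,4a,5,6,7,8-hexahydronaphthalen-2(3H)-one | O=C1CC[C@]2(C)CC[C@@H](C(C)=C)CC2=C1 | intermediate
8 | (4aS,7R,8aS)-4a-methyl-7-(prop-1-en-2-yl)octahydronaphthalen-2(1H)-one (trans-fused) | O=C1CC[C@]2(C)CC[C@@H](C(C)=C)C[C@H]2C1 | intermediate
9 | (4aS,7R,8aS)-7-(2-hydroxypropan-2-yl)-4a-methyloctahydronaphthalen-2(1H)-one | O=C1CC[C@]2(C)CC[C@@H](C(C)(C)O)C[C@H]2C1 | intermediate
10 | (4aS,7R,8aS)-4a-methyl-7-[2-(triethylsilyloxy)propan-2-yl]octahydronaphthalen-2(1H)-one | O=C1CC[C@]2(C)CC[C@@H](C(C)(C)O[Si](CC)(CC)CC)C[C@H]2C1 | intermediate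
11 | Dec–OH, (2R,4aS,7R,8aS)-2,4a-dimethyl-7-[2-(triethylsilyloxy)propan-2-yl]decahydronaphthalen-2-ol (axial OH, trans to the angular methyl) | O[C@]1(C)CC[C@]2(C)CC[C@@H](C(C)(C)O[Si](CC)(CC)CC)C[C@H]2C1 | intermediate
12 | 4-hydroxyphenylacetic acid | OC(=O)Cc1ccc(O)cc1 | starting material
13 | prop-2-en-1-yl 2-[4-(prop-2-en-1-yloxy)phenyl]acetate | C=CCOC(=O)Cc1ccc(OCC=C)cc1 | intermediate
14 | prop-2-en-1-yl 2-(3-allyl-4-hydroxyphenyl)acetate | C=CCOC(=O)Cc1ccc(O)c(CC=C)c1 | intermediate
15 | prop-2-en-1-yl 2-[3-allyl-4-(tert-butyldimethylsilyloxy)phenyl]acetate | C=CCOC(=O)Cc1ccc(O[Si](C)(C)C(C)(C)C)c(CC=C)c1 | intermediate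
16 | 2-[3-allyl-4-(tert-butyldimethylsilyloxy)phenyl]acetic acid | OC(=O)Cc1ccc(O[Si](C)(C)C(C)(C)C)c(CC=C)c1 | intermediate
17 | 2-[3-allyl-4-(tert-butyldimethylsilyloxy)phenyl]acetyl chloride | ClC(=O)Cc1ccc(O[Si](C)(C)C(C)(C)C)c(CC=C)c1 | intermediate (not isolated)
18 | Dec 2-[3-allyl-4-(tert-butyldimethylsilyloxy)phenyl]acetate | C=CCc1cc(CC(=O)O[C@]2(C)CC[C@]3(C)CC[C@@H](C(C)(C)O[Si](CC)(CC)CC)C[C@H]3C2)ccc1O[Si](C)(C)C(C)(C)C | intermediate
19 | Dec 2-Ar-3-(dimethylamino)propanoate (α-carbon epimers) | CN(C)CC(C(=O)O[C@]1(C)CC[C@]2(C)CC[C@@H](C(C)(C)O[Si](CC)(CC)CC)C[C@H]2C1)c1ccc(O[Si](C)(C)C(C)(C)C)c(CC=C)c1 | intermediate (not isolated)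
20 | trimethylammonium iodide of 19 | C[N+](C)(C)CC(C(=O)O[C@]1(C)CC[C@]2(C)CC[C@@H](C(C)(C)O[Si](CC)(CC)CC)C[C@H]2C1)c1ccc(O[Si](C)(C)C(C)(C)C)c(CC=C)c1.[I-] | intermediate (not isolated)
21 | Dec 2-Ar-prop-2-enoate | C=C(C(=O)O[C@]1(C)CC[C@]2(C)CC[C@@H](C(C)(C)O[Si](CC)(CC)CC)C[C@H]2C1)c1ccc(O[Si](C)(C)C(C)(C)C)c(CC=C)c1 | intermediate
22 | 2-(Dec-oxy)-3-Ar-buta-1,3-diene | C=C(O[C@]3(C)CC[C@]4(C)CC[C@@H](C(C)(C)O[Si](CC)(CC)CC)C[C@H]4C3)C(=C)c2ccc(O[Si](C)(C)C(C)(C)C)c(CC=C)c2 | intermediate
23 | methyl propiolate | C#CC(=O)OC | starting material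
24 | methyl 4-(Dec-oxy)-5-Ar-cyclohexa-1,4-diene-1-carboxylate | COC(=O)C1=CCC(O[C@]3(C)CC[C@]4(C)CC[C@@H](C(C)(C)O[Si](CC)(CC)CC)C[C@H]4C3)=C(c2ccc(O[Si](C)(C)C(C)(C)C)c(CC=C)c2)C1 | intermediate
25 | methyl 4-(Dec-oxy)-3-Ar-benzoate | COC(=O)c1ccc(O[C@]2(C)CC[C@]3(C)CC[C@@H](C(C)(C)O[Si](CC)(CC)CC)C[C@H]3C2)c(-c4ccc(O[Si](C)(C)C(C)(C)C)c(CC=C)c4)c1 | intermediate
26 | [4-(Dec-oxy)-3-Ar-phenyl]methanol | OCc1ccc(O[C@]2(C)CC[C@]3(C)CC[C@@H](C(C)(C)O[Si](CC)(CC)CC)C[C@H]3C2)c(-c4ccc(O[Si](C)(C)C(C)(C)C)c(CC=C)c4)c1 | intermediate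
27 | 4-(bromomethyl)-1-(Dec-oxy)-2-Ar-benzene | BrCc1ccc(O[C@]2(C)CC[C@]3(C)CC[C@@H](C(C)(C)O[Si](CC)(CC)CC)C[C@H]3C2)c(-c4ccc(O[Si](C)(C)C(C)(C)C)c(CC=C)c4)c1 | intermediate
28 | 4-allyl-1-(Dec-oxy)-2-Ar-benzene | C=CCc1ccc(O[C@]2(C)CC[C@]3(C)CC[C@@H](C(C)(C)O[Si](CC)(CC)CC)C[C@H]3C2)c(-c4ccc(O[Si](C)(C)C(C)(C)C)c(CC=C)c4)c1 | intermediate
29 | (2R,4aS,7R,8aS)-2-[4-allyl-2-(3-allyl-4-hydroxyphenyl)phenoxy]-7-(2-hydroxypropan-2-yl)-2,4a-dimethyldecahydronaphthalene | C=CCc1ccc(O[C@]2(C)CC[C@]3(C)CC[C@@H](C(C)(C)O)C[C@H]3C2)c(-c2ccc(O)c(CC=C)c2)c1 | target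

**Step count**
Total: 19 steps. Longest linear sequence: 15 steps (steps 1–6, then 11–19, from 1). The arylacetic acid branch (steps 7–10) has 4 steps.

**Steps most likely to fail**

Step 14. The cycloaddition may be slower than thermal or trace-acid decomposition of the enol-ether diene, and the aryl substituent may erode the para orientation. The fallback sets out from diene 22 and replaces the alkyne by methyl 2-chloroacrylate, a captodative alkene with the same polarisation that should react at a distinctly lower temperature. The same two bonds would form to give the chloro cycloadduct F1. DBU in the same pot would remove HCl to give 24 together with its conjugated 1,3-diene isomer F2, and DDQ would convert both into arene 25, where the route is rejoined.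

Step 13. Methylenation of the hindered, conjugated ester may stall, and the acrylate or the acid-labile diene may be lost on contact with the Lewis-acidic aluminium by-products. The fallback sets out from ester 18: the Mannich base 19 would be isolated (no methyl iodide) and its saturated ester carbonyl methylenated with dimethyltitanocene (toluene, 70 °C; neutral and aluminium-free) to the amino enol ether F3. Quaternisation with MeI to the ammonium iodide F4 and Hofmann elimination with KOtBu (THF, 0 °C) would then create the second double bond under basic conditions and deliver diene 22.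

Step 11. Ketene formation and dimerisation may outrun O-acylation of the hindered axial tertiary alkoxide. The fallback sets out from alcohol 11: the small acetyl group would be introduced first (Ac2O, DMAP, Et3N) to give the tertiary acetate F5. The aryl group would then be joined to the acetate α-carbon by palladium-catalysed enolate arylation (LiHMDS, Pd(dba)2, P(t-Bu)3, toluene, rt) with the aryl bromide F6, itself made from purchasable 2-allyl-4-bromophenol with TBSCl and imidazole. This returns to ester 18.

**Further compounds**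
F1 | step 14 | methyl 1-chloro-4-(Dec-oxy)-3-Ar-cyclohex-3-ene-1-carboxylate (C-1 epimers) | COC(=O)C1(Cl)CCC(O[C@]2(C)CC[C@]3(C)CC[C@@H](C(C)(C)O[Si](CC)(CC)CC)C[C@H]3C2)=C(c4ccc(O[Si](C)(C)C(C)(C)C)c(CC=C)c4)C1
F2 | step 14 | methyl 4-(Dec-oxy)-3-Ar-cyclohexa-1,3-diene-1-carboxylate | COC(=O)C1=CC(c4ccc(O[Si](C)(C)C(C)(C)C)c(CC=C)c4)=C(O[C@]2(C)CC[C@]3(C)CC[C@@H](C(C)(C)O[Si](CC)(CC)CC)C[C@H]3C2)CC1
F3 | step 13 | 3-Ar-2-(Dec-oxy)-N,N-dimethylbut-3-en-1-amine numbered from nitrogen, i.e. CH2=C(O-Dec)–CH(Ar)–CH2NMe2 | C=C(O[C@]1(C)CC[C@]2(C)CC[C@@H](C(C)(C)O[Si](CC)(CC)CC)C[C@H]2C1)C(CN(C)C)c1ccc(O[Si](C)(C)C(C)(C)C)c(CC=C)c1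
F4 | step 13 | trimethylammonium iodide of F3 | C=C(O[C@]1(C)CC[C@]2(C)CC[C@@H](C(C)(C)O[Si](CC)(CC)CC)C[C@H]2C1)C(C[N+](C)(C)C)c1ccc(O[Si](C)(C)C(C)(C)C)c(CC=C)c1.[I-]
F5 | step 11 | Dec acetate | CC(=O)O[C@]1(C)CC[C@]2(C)CC[C@@H](C(C)(C)O[Si](CC)(CC)CC)C[C@H]2C1
F6 | step 11 | tert-butyl(2-allyl-4-bromophenoxy)dimethylsilane | C=CCc1cc(Br)ccc1O[Si](C)(C)C(C)(C)C
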